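The numbers in the tables stem from a simulated flask with constants of no real substance; scatter was added.

**One-step world.** A one-step reaction at constant temperature loses starting material fastest at its first moment, but Wednesday's flask runs the other way.

| flask | starting material | coupling partner | precatalyst | remark |
|---|---|---|---|---|
| Wednesday's | 0.0050 M | 2 equiv | 0.5 mol% | the very flask that is asked about, followed so far |
| flask | 0.0050 M | 2.00 equiv | 0.5 mol% |  |

Wednesday's run (percent of the starting material charged)

| time / s | product / % | starting material / % |
|---|---|---|
| 20.0 | 0 | 96 |
| 40.0 | 7 | 95 |
| 60.0 | 1 | 93 |
| 80.0 | 16 | 89 |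
| 90.0 | 16 | 86 |
| 120 | 20 | 73 |

(readings scatter by 2 percentage points)

- the numbers in the tables scatter by 2 percentage points (one standard deviation)
- no earlier run changes the charge of precatalyst; that part of a forecast is a guess

* factor on the rate of making product when 5.0% of the starting material are converted if precatalyst is charged twice over
* factor on the rate when 5.0% of the starting material are converted if precatalyst is charged at 0.1 mol% instead

**Rate ladder.** Wednesday's readings put the fastest loss last, 0.260 min⁻¹ of the charge between 90.0 s and 120 s. Next comes 0.140 min⁻¹ between 60.0 s and 90.0 s, and the slowest is 0.0700 min⁻¹ up to 60.0 s. So the loss speeds up as Wednesday's flask runs: an induction period.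

**Time removed.** The loss at 120 s against the loss at 60.0 s gives a reading for the power of time in the loss, 1.95, with the scatter of the readings in it. My own reckoning assumes that the loss at a fixed time follows the precatalyst charge in proportion, which no earlier run tests. A larger charge then reaches a given conversion sooner, and dividing the rate at one charge by the rate at another, at equal conversion, removes time. The factor on the rate is the factor on the charge raised to 0.513, the fixed-conversion order. That gives 1.43 for the doubled charge and 0.438 for 0.1 mol%.

**The forecast.** It says 1.6 (1.2 to 2.1) and 0.33 (0.17 to 0.6): “I take an order of about 0.7”, which is higher than my order.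

**The result.** The flask gives 1.31 and 0.515.

    2 catalyst ⇌ resting dimer, settled at all times (K = 4.60 × 10⁵ M⁻¹)
    coupling partner + precatalyst → catalyst + spent reagent (k = 0.401 M⁻¹ s⁻¹)
    starting material + coupling partner + catalyst → product + catalyst, rate k3*[starting material]*[coupling partner]*[catalyst]/(1 + ([starting material]/sat3)) (0.0994 mM, k = 5.81 × 10⁶ M⁻² s⁻¹)

**Lost order.** The doubled charge shows an order of 0.385 and the 0.1 mol% flask shows 0.412, both lower than 0.513. Multiplied by the reading 1.95, the doubled flask's order puts the loss at a fixed time at the charge to the power 0.751, not in proportion. After 0.400 min, the flask holds 90.9% of its catalyst charge as precatalyst, 4.50% as catalyst and 4.65% as resting dimer. Without that pairing, the rate at 5.0% conversion stands at 1.76 times the actual one.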